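**Retrosynthetic overview**

1. Last bond: the (E)-4-hydroxytiglate alkene, from a C-8 phosphonopropionate ester and glycolaldehyde (Horner–Wadsworth–Emmons).
2. The ten-membered carbocycle and the C5=C6 enol-lactone alkene form together by intramolecular Wittig reaction of a butenolide C-6 ylide with the C-5 aldehyde; the oxolane (C-1 hemiketal on the C-4 hydroxyl) then closes across the ring.
3. The butenolide comes from a 3,4-disubstituted furan (singlet oxygen); the C-5 aldehyde comes from the vinyl group of linalool (ozone).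
4. Key bond C1–C10: a Stetter addition in which the lactol from (R)-linalool is the C-1 acyl anion and a furyl (E)-propenyl ketone is the acceptor. It sets C-10 and delivers C-1 as the ketone; the C-8 carbonyl is then reduced enantioselectively.
5. Ring order: furan (bought), butenolide, carbocycle, oxolane. Stereocentres: C-4 from linalool, C-10 in the Stetter step, C-8 by transfer hydrogenation, C-1 fixed by the ring.

Whichever antipode of the commercial aminoindanol triazolium salt furnishes the (R) centre at C-10 is the one used in step 6 (both are equally available); atom labels C-1 to C-15 follow germacrane (hirsutinolide) numbering.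

**Route**

Step 1
Reactants: 1 (R)-(−)-linalool
Product: 2 (5R)-5-ethenyl-5-methyloxolan-2-ol (lactol; both anomers)
Conditions: O3 (1.0 equiv, Sudan Red 7B end-point), CH2Cl2, −78 °C; then Me2S, −78 °C to rt
Reagents that add atoms: ozone, O=[O+][O-]
Why: Ozonolysis with reductive work-up cleaves the electron-rich trisubstituted alkene far faster than the vinyl group, and the 4-hydroxy aldehyde closes to the lactol; the C-4 stereocentre of linalool is not touched.

Step 2
Reactants: 3 furan-3,4-diyldimethanol
Product: 4 [4-(hydroxymethyl)furan-3-yl]methyl acetate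
Conditions: Ac2O (0.9 equiv), pyridine, CH2Cl2, 0 °C; diol and diacetate separated and recycled
Reagents that add atoms: acetic anhydride, CC(=O)OC(C)=O
Why: Statistical mono-acylation of a symmetric diol with a deficit of anhydride puts the C-13 acetate in place from the start.

Step 3
Reactants: 4 [4-(hydroxymethyl)furan-3-yl]methyl acetate
Product: 5 (4-formylfuran-3-yl)methyl acetate
Conditions: MnO2 (10 equiv), CH2Cl2, rt
Reagents that add atoms: none
Why: Manganese dioxide oxidation of a furylmethyl (benzylic-type) alcohol stops cleanly at the aldehyde and leaves the acetate alone.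

Step 4
Reactants: 5 (4-formylfuran-3-yl)methyl acetate; 6 allyl bromide
Product: 7 [4-(1-hydroxybut-3-en-1-yl)furan-3-yl]methyl acetate (racemic)
Conditions: In powder, THF/H2O (1:1), rt
Reagents that add atoms: none
Why: Indium-mediated Barbier allylation in water adds the three carbons C-9, C-10 and C-14 without touching the acetate; the carbinol centre is erased in step 5.

Step 5
Reactants: 7 [4-(1-hydroxybut-3-en-1-yl)furan-3-yl]methyl acetate
Product: 9 [4-[(2E)-but-2-enoyl]furan-3-yl]methyl acetate, via allyl ketone 8 (not isolated)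
Conditions: MnO2, CH2Cl2, rt; filter; then 1,8-diazabicyclo[5.4.0]undec-7-ene (DBU, 5 mol %), CH2Cl2, rt
Reagents that add atoms: none
Why: Oxidation of the furyl carbinol gives the β,γ-unsaturated ketone, which base moves into conjugation to give the thermodynamically preferred (E)-enone.

Step 6
Reactants: 2 (5R)-5-ethenyl-5-methyloxolan-2-ol; 9 [4-[(2E)-but-2-enoyl]furan-3-yl]methyl acetate
Product: 10 [4-[(3R,7R)-7-hydroxy-3,7-dimethyl-4-oxonon-8-enoyl]furan-3-yl]methyl acetate (open keto alcohol in equilibrium with its cyclic hemiketal)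
Conditions: cis-5a,10b-dihydro-2-(pentafluorophenyl)-4H,6H-indeno[2,1-b][1,2,4]triazolo[4,3-d][1,4]oxazinium tetrafluoroborate (20 mol %, the enantiomer that leads to the (R) centre at C-10), i-Pr2NEt (20 mol %), catechol (20 mol %), t-amyl alcohol, 40 °C
Reagents that add atoms: none
Why: Proposed new method: the triazolylidene adds to the open hydroxy-aldehyde form of lactol 2 to give the Breslow intermediate (an acyl anion at C-1), which adds 1,4 to the β-carbon of enone 9 on the face left open by the aminoindanol wall, forming C1–C10 and setting C-10 (R) under catalyst control (the C-10 epimers are diastereomers because C-4 is fixed, and are separated on silica); the closest known reactions are the thiazolium-catalysed Stetter addition of aliphatic aldehydes to β-substituted enones and the triazolium-catalysed asymmetric intermolecular Stetter addition of aliphatic aldehydes to β-substituted nitroalkenes.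

Step 7
Reactants: 10 [4-[(3R,7R)-7-hydroxy-3,7-dimethyl-4-oxonon-8-enoyl]furan-3-yl]methyl acetate
Product: 11 [4-[(1S,3R,7R)-1,7-dihydroxy-3,7-dimethyl-4-oxonon-8-en-1-yl]furan-3-yl]methyl acetate
Conditions: RuCl(p-cymene)[(S,S)-N-tosyl-1,2-diphenylethylenediamine] (2 mol %), HCO2Na (5 equiv), H2O/DMF (1:1), 40 °C; chromatography on Et3N-washed silica
Reagents that add atoms: none
Why: Noyori asymmetric transfer hydrogenation reduces the furyl (aryl-type) ketone and not the hindered dialkyl ketone, and the (S,S) catalyst delivers hydride to give the (S) carbinol at C-8 by analogy with acetophenone; the near-neutral formate medium avoids spiroketal formation and C-10 epimerisation.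

Step 8
Reactants: 11 [4-[(1S,3R,7R)-1,7-dihydroxy-3,7-dimethyl-4-oxonon-8-en-1-yl]furan-3-yl]methyl acetate; 12 2-(diethoxyphosphoryl)propanoic acid
Product: 13 (1S,3R,7R)-1-[4-(acetoxymethyl)furan-3-yl]-7-hydroxy-3,7-dimethyl-4-oxonon-8-en-1-yl 2-(diethoxyphosphoryl)propanoate (both epimers at the phosphonate-bearing carbon)
Conditions: N,N'-dicyclohexylcarbodiimide, 4-(dimethylamino)pyridine (10 mol %), CH2Cl2, 0 °C to rt
Reagents that add atoms: none
Why: Steglich esterification acylates the secondary C-8 hydroxyl only (the C-4 hydroxyl is tertiary), blocking C-8 against spiroketal formation and lactone migration and installing the handle for the side chain.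

Step 9
Reactants: 13 (1S,3R,7R)-1-[4-(acetoxymethyl)furan-3-yl]-7-hydroxy-3,7-dimethyl-4-oxonon-8-en-1-yl 2-(diethoxyphosphoryl)propanoate
Product: 15 (1S,3R,7R)-1-[4-(acetoxymethyl)-2-hydroxy-5-oxo-2,5-dihydrofuran-3-yl]-7-hydroxy-3,7-dimethyl-4-oxonon-8-en-1-yl 2-(diethoxyphosphoryl)propanoate (C-6 epimers), via furan endoperoxide 14 (not isolated)
Conditions: O2, tetraphenylporphyrin (1 mol %), hν (visible), CH2Cl2, −78 °C; then i-Pr2NEt (1.5 equiv), −78 to 0 °C
Reagents that add atoms: oxygen (as singlet oxygen), O=O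
Why: Singlet oxygen adds [4+2] across the furan and the hindered amine then removes the less hindered bridgehead hydrogen (next to CH2OAc) in a Kornblum–DeLaMare fragmentation, so C-12 becomes the lactone carbonyl and C-6 the hemiacetal carbon; the vinyl group has no allylic hydrogen and does not react.

Step 10
Reactants: 15 (1S,3R,7R)-1-[4-(acetoxymethyl)-2-hydroxy-5-oxo-2,5-dihydrofuran-3-yl]-7-hydroxy-3,7-dimethyl-4-oxonon-8-en-1-yl 2-(diethoxyphosphoryl)propanoate
Product: 16 (1S,3R,7R)-1-[4-(acetoxymethyl)-2-hydroxy-5-oxo-2,5-dihydrofuran-3-yl]-7-hydroxy-3,7-dimethyl-4,8-dioxooctyl 2-(diethoxyphosphoryl)propanoate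
Conditions: O3, CH2Cl2, −78 °C; then Me2S, −78 °C to rt
Reagents that add atoms: ozone, O=[O+][O-]
Why: Ozonolysis now finds only one electron-rich alkene, the vinyl group (the butenolide alkene is tetrasubstituted and doubly deactivated), and unlike periodate it does not cleave the α-hydroxy aldehyde it forms.

Step 11
Reactants: 16 (1S,3R,7R)-1-[4-(acetoxymethyl)-2-hydroxy-5-oxo-2,5-dihydrofuran-3-yl]-7-hydroxy-3,7-dimethyl-4,8-dioxooctyl 2-(diethoxyphosphoryl)propanoate
Product: 20 (1S,4R,8S,10R)-13-acetoxy-8-[2-(diethoxyphosphoryl)propanoyloxy]-1-hydroxy-1,4-epoxygermacra-5E,7(11)-dien-12,6-olide, via phosphonium bromide 17 (not isolated), via phosphorus ylide 18 (not isolated), via macrocyclic keto alcohol 19 (not isolated)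
Conditions: Ph3P·HBr (1.05 equiv), MeCN, rt; then added over 12 h to Et3N (3 equiv), MeCN, 40 °C, final concentration 0.001 mol per litre
Reagents that add atoms: none
Why: Intramolecular Wittig olefination: the pseudo-acid hydroxyl is exchanged for Ph3P+ as with lactols, Et3N gives the stabilised butenolide ylide (too weak a base to touch the phosphonate), and this olefinates the α-oxygenated C-5 aldehyde in preference to the hindered C-1 ketone; the ten-membered ring admits only the cis-in-ring (5E) alkene, and the C-1 ketone then closes on the C-4 hydroxyl across the ring from the only accessible face, fixing C-1 as S.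

Step 12
Reactants: 20 (1S,4R,8S,10R)-13-acetoxy-8-[2-(diethoxyphosphoryl)propanoyloxy]-1-hydroxy-1,4-epoxygermacra-5E,7(11)-dien-12,6-olide; 21 glycolaldehyde dimer (1,4-dioxane-2,5-diol)
Product: 23 8α-(4-hydroxytigloyloxy)hirsutinolide 13-O-acetate (the target), via glycolaldehyde 22 (not isolated)
Conditions: LiCl (3 equiv), i-Pr2NEt (2 equiv), MeCN, rt
Reagents that add atoms: none
Why: Horner–Wadsworth–Emmons olefination under Masamune–Roush conditions: the lithium-chelated phosphonate is deprotonated by the weak amine and condenses with monomeric glycolaldehyde released from its dimer to give the (E)-trisubstituted enoate with the free hydroxyl in place, erasing the epimeric phosphonate centre and leaving acetate, hemiketal and enol lactone alone.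

**Compound list**

1 | (R)-(−)-linalool, (3R)-3,7-dimethylocta-1,6-dien-3-ol | C=C[C@](C)(O)CCC=C(C)C | starting material
2 | (5R)-5-ethenyl-5-methyloxolan-2-ol (both anomers) | C=C[C@@]1(C)CCC(O)O1 | intermediate
3 | furan-3,4-diyldimethanol | OCc1cocc1CO | starting material
4 | [4-(hydroxymethyl)furan-3-yl]methyl acetate | CC(=O)OCc1cocc1CO | intermediate
5 | (4-formylfuran-3-yl)methyl acetate | CC(=O)OCc1cocc1C=O | intermediate
6 | allyl bromide (3-bromoprop-1-ene) | C=CCBr | starting material
7 | [4-(1-hydroxybut-3-en-1-yl)furan-3-yl]methyl acetate (racemic) | CC(=O)OCc1cocc1C(O)CC=C | intermediate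
8 | [4-(but-3-enoyl)furan-3-yl]methyl acetate | CC(=O)OCc1cocc1C(=O)CC=C | intermediate
9 | [4-[(2E)-but-2-enoyl]furan-3-yl]methyl acetate | CC(=O)OCc1cocc1C(=O)/C=C/C | intermediate
10 | [4-[(3R,7R)-7-hydroxy-3,7-dimethyl-4-oxonon-8-enoyl]furan-3-yl]methyl acetate | C=C[C@](C)(O)CCC(=O)[C@H](C)CC(=O)c1cocc1COC(C)=O | intermediate
11 | [4-[(1S,3R,7R)-1,7-dihydroxy-3,7-dimethyl-4-oxonon-8-en-1-yl]furan-3-yl]methyl acetate | C=C[C@](C)(O)CCC(=O)[C@H](C)C[C@H](O)c1cocc1COC(C)=O | intermediate
12 | 2-(diethoxyphosphoryl)propanoic acid (racemic) | CCOP(=O)(OCC)C(C)C(=O)O | starting material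
13 | (1S,3R,7R)-1-[4-(acetoxymethyl)furan-3-yl]-7-hydroxy-3,7-dimethyl-4-oxonon-8-en-1-yl 2-(diethoxyphosphoryl)propanoate (epimers at the phosphonate carbon) | C=C[C@](C)(O)CCC(=O)[C@H](C)C[C@H](OC(=O)C(C)P(=O)(OCC)OCC)c1cocc1COC(C)=O | intermediate
14 | 2,3,7-trioxabicyclo[2.2.1]hept-5-ene (furan endoperoxide) of 13 | C=C[C@](C)(O)CCC(=O)[C@H](C)C[C@H](OC(=O)C(C)P(=O)(OCC)OCC)C1=C(COC(C)=O)C2OOC1O2 | intermediate
15 | (1S,3R,7R)-1-[4-(acetoxymethyl)-2-hydroxy-5-oxo-2,5-dihydrofuran-3-yl]-7-hydroxy-3,7-dimethyl-4-oxonon-8-en-1-yl 2-(diethoxyphosphoryl)propanoate | C=C[C@](C)(O)CCC(=O)[C@H](C)C[C@H](OC(=O)C(C)P(=O)(OCC)OCC)C1=C(COC(C)=O)C(=O)OC1O | intermediate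
16 | (1S,3R,7R)-1-[4-(acetoxymethyl)-2-hydroxy-5-oxo-2,5-dihydrofuran-3-yl]-7-hydroxy-3,7-dimethyl-4,8-dioxooctyl 2-(diethoxyphosphoryl)propanoate | O=C[C@](C)(O)CCC(=O)[C@H](C)C[C@H](OC(=O)C(C)P(=O)(OCC)OCC)C1=C(COC(C)=O)C(=O)OC1O | intermediate
17 | triphenylphosphonium bromide of 16 (Ph3P+ in place of the C-6 hydroxyl) | O=C[C@](C)(O)CCC(=O)[C@H](C)C[C@H](OC(=O)C(C)P(=O)(OCC)OCC)C1=C(COC(C)=O)C(=O)OC1[P+](c1ccccc1)(c1ccccc1)c1ccccc1.[Br-] | intermediate
18 | C-6 triphenylphosphorane (ylide) from 17 | O=C[C@](C)(O)CCC(=O)[C@H](C)C[C@H](OC(=O)C(C)P(=O)(OCC)OCC)C1=C(COC(C)=O)C(=O)OC1=P(c1ccccc1)(c1ccccc1)c1ccccc1 | intermediate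
19 | (4R,8S,10R)-13-acetoxy-8-[2-(diethoxyphosphoryl)propanoyloxy]-4-hydroxy-1-oxogermacra-5E,7(11)-dien-12,6-olide (open form of 20) | CC(=O)OCC1=C2/C(=C\[C@](C)(O)CCC(=O)[C@H](C)C[C@@H]2OC(=O)C(C)P(=O)(OCC)OCC)OC1=O | intermediate
20 | (1S,4R,8S,10R)-13-acetoxy-8-[2-(diethoxyphosphoryl)propanoyloxy]-1-hydroxy-1,4-epoxygermacra-5E,7(11)-dien-12,6-olide | CC(=O)OCC1=C2/C(=C\[C@@]3(C)CC[C@](O)(O3)[C@H](C)C[C@@H]2OC(=O)C(C)P(=O)(OCC)OCC)OC1=O | intermediate
21 | glycolaldehyde dimer (1,4-dioxane-2,5-diol) | OC1COC(O)CO1 | starting material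
22 | glycolaldehyde | OCC=O | intermediate
23 | 8α-(4-hydroxytigloyloxy)hirsutinolide 13-O-acetate, (1S,4R,8S,10R)-13-acetoxy-1-hydroxy-8-[(2E)-4-hydroxy-2-methylbut-2-enoyloxy]-1,4-epoxygermacra-5E,7(11)-dien-12,6-olide | CC(=O)OCC1=C2/C(=C\[C@@]3(C)CC[C@](O)(O3)[C@H](C)C[C@@H]2OC(=O)/C(C)=C/CO)OC1=O | target

**Step count and risks**

Total step count: 12. Longest linear sequence: 11 steps (from 3 to 23, steps 2 to 12).

The three steps most likely to fail are steps 6, 9 and 11.

The Stetter union (step 6) asks a lactol-masked aliphatic aldehyde to add to a β-methyl enone with catalyst control at C-10; low conversion or a poor epimer ratio is the main danger. The fallback moves the acyl anion to the other fragment and makes the C8–C9 bond instead. It sets out from 2: isopropenylmagnesium bromide (CH2=C(CH3)MgBr, 3 equiv, THF, 0 °C) opens the lactol to (6R)-2,6-dimethylocta-1,7-diene-3,6-diol F1, and MnO2 oxidises the allylic alcohol to (6R)-6-hydroxy-2,6-dimethylocta-1,7-dien-3-one F2. Furan aldehyde 5, a much better Stetter donor, is then added to the terminal carbon of F2 with 3-benzyl-5-(2-hydroxyethyl)-4-methylthiazolium chloride or the (5aS,10bR) form of the aminoindanol triazolium salt; C-10 is set when the enolate is protonated. This comes back to the route at 10; the C-10 epimers are separated and the wrong one is recycled by equilibration with DBU.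

The furan oxidation (step 9) relies on the base choosing between two flanked bridgehead hydrogens, so a mixture of regioisomeric hydroxybutenolides is possible. The fallback fixes the regiochemistry with silicon before the oxidation. It sets out from 13: C–H silylation with [Ir(cod)OMe]2, 4,4'-di-tert-butyl-2,2'-bipyridine, Et3SiH and norbornene (THF, 80 °C) puts a triethylsilyl group on the less hindered furan α-carbon to give (1S,3R,7R)-1-[4-(acetoxymethyl)-5-(triethylsilyl)furan-3-yl]-7-hydroxy-3,7-dimethyl-4-oxonon-8-en-1-yl 2-(diethoxyphosphoryl)propanoate F3, whose regioisomer can be removed. Photooxygenation then turns the silyl-bearing carbon into the lactone carbonyl (silyl shift to the peroxide, hydrolysis) and comes back to the route at 15.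

The ring closure (step 11) must form a ten-membered ring while the ylide ignores the C-1 ketone, which could give a six-membered ring instead; oligomers are the other danger. The fallback replaces the Wittig reaction by a reversible vinylogous aldol addition with selective trapping. It sets out from 15: NaBH4 (CH2Cl2/EtOH, −78 °C, then pH 3) reduces the masked aldehyde to give the butenolide (1S,3R,7R)-1-[4-(acetoxymethyl)-5-oxo-2,5-dihydrofuran-3-yl]-7-hydroxy-3,7-dimethyl-4-oxonon-8-en-1-yl 2-(diethoxyphosphoryl)propanoate F4, and ozonolysis gives the aldehyde (1S,3R,7R)-1-[4-(acetoxymethyl)-5-oxo-2,5-dihydrofuran-3-yl]-7-hydroxy-3,7-dimethyl-4,8-dioxooctyl 2-(diethoxyphosphoryl)propanoate F5. Lithium-free DBU under high dilution closes the ring to the macrocyclic aldol adduct F6 (an adduct with the ketone reverts, and the phosphonate is not engaged without a lithium salt). MsCl/Et3N converts only its secondary hydroxyl into the mesylate F7, and DBU eliminates this to 19, which closes to the hemiketal and comes back to the route at 20.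

**Further compounds**

F1 | step 6 | (6R)-2,6-dimethylocta-1,7-diene-3,6-diol (both C-3 epimers) | C=C[C@](C)(O)CCC(O)C(C)=C
F2 | step 6 | (6R)-6-hydroxy-2,6-dimethylocta-1,7-dien-3-one | C=C[C@](C)(O)CCC(=O)C(C)=C
F3 | step 9 | (1S,3R,7R)-1-[4-(acetoxymethyl)-5-(triethylsilyl)furan-3-yl]-7-hydroxy-3,7-dimethyl-4-oxonon-8-en-1-yl 2-(diethoxyphosphoryl)propanoate | C=C[C@](C)(O)CCC(=O)[C@H](C)C[C@H](OC(=O)C(C)P(=O)(OCC)OCC)c1coc([Si](CC)(CC)CC)c1COC(C)=O
F4 | step 11 | (1S,3R,7R)-1-[4-(acetoxymethyl)-5-oxo-2,5-dihydrofuran-3-yl]-7-hydroxy-3,7-dimethyl-4-oxonon-8-en-1-yl 2-(diethoxyphosphoryl)propanoate | C=C[C@](C)(O)CCC(=O)[C@H](C)C[C@H](OC(=O)C(C)P(=O)(OCC)OCC)C1=C(COC(C)=O)C(=O)OC1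
F5 | step 11 | (1S,3R,7R)-1-[4-(acetoxymethyl)-5-oxo-2,5-dihydrofuran-3-yl]-7-hydroxy-3,7-dimethyl-4,8-dioxooctyl 2-(diethoxyphosphoryl)propanoate | O=C[C@](C)(O)CCC(=O)[C@H](C)C[C@H](OC(=O)C(C)P(=O)(OCC)OCC)C1=C(COC(C)=O)C(=O)OC1
F6 | step 11 | macrocyclic aldol adduct, (4R,8S,10R)-13-acetoxy-8-[2-(diethoxyphosphoryl)propanoyloxy]-4,5-dihydroxy-1-oxogermacr-7(11)-en-12,6-olide (C-5 and C-6 epimers) | CC(=O)OCC1=C2C(OC1=O)C(O)[C@](C)(O)CCC(=O)[C@H](C)C[C@@H]2OC(=O)C(C)P(=O)(OCC)OCC
F7 | step 11 | C-5 methanesulfonate of the aldol adduct | CC(=O)OCC1=C2C(OC1=O)C(OS(C)(=O)=O)[C@](C)(O)CCC(=O)[C@H](C)C[C@@H]2OC(=O)C(C)P(=O)(OCC)OCC
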